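**Plan**

- Retrosynthesis: C2 of ring C is removed (O1–C2 and C2–C3) to give a deoxybenzoin. Ring A is then opened at C4a–C5 into a linear 3,5,7-trioxo ester. That chain is cut between C4a and C4 into a triketide and a ring-B arylacetyl unit, and the three prenyl C–C bonds go back to prenyl bromide.
- Enabling feature: C6 and C8 of ring A are, in the open chain, the two methine carbons lying between carbonyl groups (chain C2 and C4; chain C1 becomes C5, chain C6 becomes C4a). Both prenyl groups can therefore be put on by enolate alkylation before ring A exists. The resulting ring A is symmetric, so either ortho-hydroxyl closes ring C to the same isoflavone.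
- Forward: ring B is built from 2,4-dihydroxybenzaldehyde into an arylacetic Weinreb amide (steps 1–6). The diprenyl dioxo ester comes from 4-hydroxy-6-methyl-2-pyrone (steps 7–9). Trianion acylation joins the chain (step 10), Claisen closure forms ring A (step 11), formylative closure forms ring C (step 12), and deprotection follows (step 13).
- Stereochemistry: the target has no stereocentre and no stereogenic double bond. The stereocentres of the open-chain intermediates disappear on aromatisation.

Key step: step 11

Remark: polycarbonyl intermediates are drawn as keto tautomers and are used as mixtures of epimers and enol forms. Anions formed by simple deprotonation of a numbered compound are treated as forms of that compound and are not numbered separately.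

**Route**

Step 1
Reactants: 1 2,4-dihydroxybenzaldehyde; 2 prenyl bromide
Product: 3 2,4-dihydroxy-3-(3-methylbut-2-enyl)benzaldehyde
Conditions: KOH (10% aq.), H2O, 0 °C to rt
Reagents that add atoms: prenyl bromide (compound 2), CC(C)=CCBr
Why: Phenoxide C-alkylation in water, where the protic medium suppresses O-alkylation, should place the prenyl group mainly on C3, the ring carbon activated by both oxygens, with the 5-prenyl and O-prenyl isomers removed by chromatography.

Step 2
Reactants: 3 2,4-dihydroxy-3-(3-methylbut-2-enyl)benzaldehyde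
Product: 4 2-hydroxy-4-(methoxymethoxy)-3-(3-methylbut-2-enyl)benzaldehyde
Conditions: MOMCl (1.1 equiv), K2CO3, acetone, 0 °C to rt
Reagents that add atoms: chloromethyl methyl ether, COCCl
Why: Williamson-type O-alkylation should occur only at the 4-hydroxyl, because the 2-hydroxyl is held in a hydrogen bond to the aldehyde and is screened by the neighbouring prenyl group.

Step 3
Reactants: 4 2-hydroxy-4-(methoxymethoxy)-3-(3-methylbut-2-enyl)benzaldehyde
Product: 5 2-methoxy-4-(methoxymethoxy)-3-(3-methylbut-2-enyl)benzaldehyde
Conditions: MeI, K2CO3, DMF, 40 °C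
Reagents that add atoms: iodomethane, CI
Why: Williamson O-methylation of the one remaining, chelated phenol is forced by K2CO3 in a dipolar aprotic solvent, and no other acidic site is present.

Step 4
Reactants: 5 2-methoxy-4-(methoxymethoxy)-3-(3-methylbut-2-enyl)benzaldehyde
Product: 7 2-[2-methoxy-4-(methoxymethoxy)-3-(3-methylbut-2-enyl)phenyl]acetonitrile, via tosylvinyl formamide 6 (not isolated)
Conditions: TosMIC (1.2 equiv), KOt-Bu (2.5 equiv), DME, −50 °C; then MeOH, reflux
Reagents that add atoms: p-toluenesulfonylmethyl isocyanide (TosMIC), [C-]#[N+]CS(=O)(=O)c1ccc(C)cc1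
Why: Van Leusen reductive cyanation, in which the TosMIC anion adds to the aldehyde in the cold and opens to vinyl formamide 6, which on methanolysis loses methyl formate and sulfinate to give the one-carbon-homologated nitrile while the base-stable acetal, ether and prenyl groups are untouched.

Step 5
Reactants: 7 2-[2-methoxy-4-(methoxymethoxy)-3-(3-methylbut-2-enyl)phenyl]acetonitrile
Product: 8 2-[2-methoxy-4-(methoxymethoxy)-3-(3-methylbut-2-enyl)phenyl]acetic acid
Conditions: KOH, EtOH/H2O, reflux; then 1 M HCl to pH 4, 0 °C
Reagents that add atoms: water, O (delivered as hydroxide from KOH, [K+].[OH-])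
Why: Alkaline nitrile hydrolysis runs through the primary amide to the carboxylate; the MOM acetal and the prenyl alkene are inert to hydroxide, and the acid is set free cold at pH 4 so that the acetal survives.

Step 6
Reactants: 8 2-[2-methoxy-4-(methoxymethoxy)-3-(3-methylbut-2-enyl)phenyl]acetic acid
Product: 10 N-methoxy-N-methyl-2-[2-methoxy-4-(methoxymethoxy)-3-(3-methylbut-2-enyl)phenyl]acetamide, via acyl imidazolide 9 (not isolated)
Conditions: CDI (1.2 equiv), CH2Cl2, rt; then MeNHOMe·HCl (1.5 equiv), rt
Reagents that add atoms: N,O-dimethylhydroxylamine hydrochloride, CNOC.Cl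
Why: Amide coupling through acyl imidazolide 9 (carbonyldiimidazole activation) should give the Weinreb amide under essentially neutral conditions that spare the acetal.

Step 7
Reactants: 11 4-hydroxy-6-methyl-2-pyrone
Product: 12 methyl 3,5-dioxohexanoate
Conditions: Mg(OMe)2 (2 equiv), MeOH, reflux; then cold 1 M HCl
Reagents that add atoms: methanol, CO (delivered as Mg(OMe)2, C[O-].C[O-].[Mg+2])
Why: Lactone alcoholysis, in which methoxide opens the 2-pyrone at its carbonyl and magnesium chelation of the resulting dienolate holds the open-chain dioxo ester against reclosure.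

Step 8
Reactants: 12 methyl 3,5-dioxohexanoate; 2 prenyl bromide
Product: 13 methyl 4-(3-methylbut-2-enyl)-3,5-dioxohexanoate
Conditions: NaH (1.0 equiv), THF, 0 °C; then 2 (0.95 equiv), 0 °C to rt
Reagents that add atoms: prenyl bromide (compound 2), CC(C)=CCBr
Why: Enolate C-alkylation of the β-diketone monoanion, which is localised on C4 (the most acidic carbon, between two ketones); the soft allylic bromide favours carbon over oxygen, and a slight deficit of 2 limits double alkylation.

Step 9
Reactants: 13 methyl 4-(3-methylbut-2-enyl)-3,5-dioxohexanoate; 2 prenyl bromide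
Product: 14 methyl 2,4-bis(3-methylbut-2-enyl)-3,5-dioxohexanoate
Conditions: LiN(i-Pr)2 (2.1 equiv), THF, −78 to 0 °C; then 2 (1.0 equiv), −78 to 0 °C; aq. NH4Cl
Reagents that add atoms: prenyl bromide (compound 2), CC(C)=CCBr
Why: Dianion alkylation, in which the second deprotonation takes place at C2 (between ketone and ester) and the dianion reacts at this last-formed, most basic carbon, while C4 is already tertiary and would have to become quaternary.

Step 10
Reactants: 14 methyl 2,4-bis(3-methylbut-2-enyl)-3,5-dioxohexanoate; 10 N-methoxy-N-methyl-2-[2-methoxy-4-(methoxymethoxy)-3-(3-methylbut-2-enyl)phenyl]acetamide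
Product: 16 methyl 8-[2-methoxy-4-(methoxymethoxy)-3-(3-methylbut-2-enyl)phenyl]-2,4-bis(3-methylbut-2-enyl)-3,5,7-trioxooctanoate, via tetrahedral Weinreb adduct 15 (not isolated)
Conditions: 14 (1.3 equiv), LiN(i-Pr)2 (4.0 equiv), THF, −78 to 0 °C; then 10 (1.0 equiv), −78 to −20 °C; aq. NH4Cl, 0 °C; crude product used directly
Reagents that add atoms: none
Why: Polyanion acylation (Weinreb ketone synthesis), in which three equivalents of base give the 2,4,6-trianion whose terminal carbanion is the last formed and most nucleophilic site and whose ester is masked as its enolate, while the chelated adduct 15 blocks over-addition and releases the ketone only on work-up.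

Step 11
Reactants: 16 methyl 8-[2-methoxy-4-(methoxymethoxy)-3-(3-methylbut-2-enyl)phenyl]-2,4-bis(3-methylbut-2-enyl)-3,5,7-trioxooctanoate
Product: 18 2-[2-methoxy-4-(methoxymethoxy)-3-(3-methylbut-2-enyl)phenyl]-1-[2,4,6-trihydroxy-3,5-bis(3-methylbut-2-enyl)phenyl]ethanone, via cyclohexanetrione tautomer 17 (not isolated)
Conditions: Mg(OMe)2 (4 equiv), MeOH, rt to 50 °C, argon; then cold 0.5 M HCl to pH 5
Reagents that add atoms: none
Why: Mg(OMe)2 should turn 16 into a magnesium-chelated polyenolate in which chain C6, the only methylene between two ketones, attacks the ester carbonyl C1; loss of methoxide gives triketone 17, whose enolisation to the phloroglucinol is irreversible and drives the sequence. The closest known reaction is the intramolecular Claisen (Dieckmann-type) cyclisation of 3,5,7-trioxo esters to acylphloroglucinols, applied here to a chain carrying two prenyl groups. The new bond (C4a–C5 of the target) closes the six-membered carbocyclic ring A in the 6-exo-trig mode. No stereocentre is formed, and the two stereocentres of 16 at chain C2 and C4 become sp2 ring carbons, so all epimers and enol forms converge on one product. The step needs Claisen closure to win over aldol closure: attack of chain C2 on the C7 ketone would give a quaternary carbon that cannot aromatise and so reverts by retro-aldol; the benzylic C8 is far less acidic than C6 and the C3 ketone it would attack is flanked by two tertiary carbons; and lactonisation to a 2-pyrone is reopened by methoxide as in step 7.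

Step 12
Reactants: 18 2-[2-methoxy-4-(methoxymethoxy)-3-(3-methylbut-2-enyl)phenyl]-1-[2,4,6-trihydroxy-3,5-bis(3-methylbut-2-enyl)phenyl]ethanone
Product: 20 5,7-dihydroxy-3-[2-methoxy-4-(methoxymethoxy)-3-(3-methylbut-2-enyl)phenyl]-6,8-bis(3-methylbut-2-enyl)chromen-4-one, via enaminone 19 (not isolated)
Conditions: Me2NCH(OMe)2 (1.5 equiv), THF, 60 °C, argon
Reagents that add atoms: N,N-dimethylformamide dimethyl acetal, COC(OC)N(C)C
Why: Enaminone formation at the benzylic methylene (activated by ketone and aryl group) and then addition–elimination by an ortho-hydroxyl with loss of dimethylamine closes the 4-pyranone ring C; the two ortho-hydroxyls of ring A are equivalent by symmetry, so only one isoflavone can form, and the small excess of acetal at moderate temperature limits O-methylation.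

Step 13
Reactants: 20 5,7-dihydroxy-3-[2-methoxy-4-(methoxymethoxy)-3-(3-methylbut-2-enyl)phenyl]-6,8-bis(3-methylbut-2-enyl)chromen-4-one
Product: 21 5,7-dihydroxy-3-[4-hydroxy-2-methoxy-3-(3-methylbut-2-enyl)phenyl]-6,8-bis(3-methylbut-2-enyl)chromen-4-one
Conditions: HCl (3 M aq.), MeOH, 40 °C
Reagents that add atoms: none
Why: Acid-catalysed acetal cleavage (transacetalisation to dimethoxymethane) frees the 4'-hydroxyl, and dilute acid at moderate temperature is the usual way to unmask MOM ethers next to ortho-prenyl phenols without cyclisation to chromans.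

**Compound list**

1 | 2,4-dihydroxybenzaldehyde | O=Cc1ccc(O)cc1O | starting material
2 | prenyl bromide (1-bromo-3-methylbut-2-ene) | CC(C)=CCBr | starting material
3 | 2,4-dihydroxy-3-(3-methylbut-2-enyl)benzaldehyde | O=Cc1ccc(O)c(CC=C(C)C)c1O | intermediate
4 | 2-hydroxy-4-(methoxymethoxy)-3-(3-methylbut-2-enyl)benzaldehyde | O=Cc1ccc(OCOC)c(CC=C(C)C)c1O | intermediate
5 | 2-methoxy-4-(methoxymethoxy)-3-(3-methylbut-2-enyl)benzaldehyde | COc1c(C=O)ccc(OCOC)c1CC=C(C)C | intermediate
6 | N-{2-[2-methoxy-4-(methoxymethoxy)-3-(3-methylbut-2-enyl)phenyl]-1-(4-methylphenylsulfonyl)ethenyl}formamide (alkene geometry not defined; not isolated) | COc1c(C=C(NC=O)S(=O)(=O)c2ccc(C)cc2)ccc(OCOC)c1CC=C(C)C | intermediate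
7 | 2-[2-methoxy-4-(methoxymethoxy)-3-(3-methylbut-2-enyl)phenyl]acetonitrile | COc1c(CC#N)ccc(OCOC)c1CC=C(C)C | intermediate
8 | 2-[2-methoxy-4-(methoxymethoxy)-3-(3-methylbut-2-enyl)phenyl]acetic acid | COc1c(CC(=O)O)ccc(OCOC)c1CC=C(C)C | intermediate
9 | 1-(imidazol-1-yl)-2-[2-methoxy-4-(methoxymethoxy)-3-(3-methylbut-2-enyl)phenyl]ethanone (not isolated) | COc1c(CC(=O)n2ccnc2)ccc(OCOC)c1CC=C(C)C | intermediate
10 | N-methoxy-N-methyl-2-[2-methoxy-4-(methoxymethoxy)-3-(3-methylbut-2-enyl)phenyl]acetamide | COc1c(CC(=O)N(C)OC)ccc(OCOC)c1CC=C(C)C | intermediate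
11 | 4-hydroxy-6-methyl-2-pyrone | Cc1cc(O)cc(=O)o1 | starting material
12 | methyl 3,5-dioxohexanoate | COC(=O)CC(=O)CC(C)=O | intermediate
13 | methyl 4-(3-methylbut-2-enyl)-3,5-dioxohexanoate (racemic, enol mixture) | COC(=O)CC(=O)C(CC=C(C)C)C(C)=O | intermediate
14 | methyl 2,4-bis(3-methylbut-2-enyl)-3,5-dioxohexanoate (mixture of epimers and enol forms) | COC(=O)C(CC=C(C)C)C(=O)C(CC=C(C)C)C(C)=O | intermediate
15 | methyl 7-hydroxy-7-[methoxy(methyl)amino]-8-[2-methoxy-4-(methoxymethoxy)-3-(3-methylbut-2-enyl)phenyl]-2,4-bis(3-methylbut-2-enyl)-3,5-dioxooctanoate (present as its lithium chelate, drawn neutral; mixture of epimers; not isolated) | COC(=O)C(CC=C(C)C)C(=O)C(CC=C(C)C)C(=O)CC(O)(Cc1ccc(OCOC)c(CC=C(C)C)c1OC)N(C)OC | intermediate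
16 | methyl 8-[2-methoxy-4-(methoxymethoxy)-3-(3-methylbut-2-enyl)phenyl]-2,4-bis(3-methylbut-2-enyl)-3,5,7-trioxooctanoate (mixture of epimers and enol forms) | COC(=O)C(CC=C(C)C)C(=O)C(CC=C(C)C)C(=O)CC(=O)Cc1ccc(OCOC)c(CC=C(C)C)c1OC | intermediate
17 | 2-{2-[2-methoxy-4-(methoxymethoxy)-3-(3-methylbut-2-enyl)phenyl]acetyl}-4,6-bis(3-methylbut-2-enyl)cyclohexane-1,3,5-trione (mixture of epimers; not isolated) | COc1c(CC(=O)C2C(=O)C(CC=C(C)C)C(=O)C(CC=C(C)C)C2=O)ccc(OCOC)c1CC=C(C)C | intermediate
18 | 2-[2-methoxy-4-(methoxymethoxy)-3-(3-methylbut-2-enyl)phenyl]-1-[2,4,6-trihydroxy-3,5-bis(3-methylbut-2-enyl)phenyl]ethanone | COc1c(CC(=O)c2c(O)c(CC=C(C)C)c(O)c(CC=C(C)C)c2O)ccc(OCOC)c1CC=C(C)C | intermediate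
19 | 3-(dimethylamino)-2-[2-methoxy-4-(methoxymethoxy)-3-(3-methylbut-2-enyl)phenyl]-1-[2,4,6-trihydroxy-3,5-bis(3-methylbut-2-enyl)phenyl]prop-2-en-1-one (alkene geometry not defined; not isolated) | COc1c(C(=CN(C)C)C(=O)c2c(O)c(CC=C(C)C)c(O)c(CC=C(C)C)c2O)ccc(OCOC)c1CC=C(C)C | intermediate
20 | 5,7-dihydroxy-3-[2-methoxy-4-(methoxymethoxy)-3-(3-methylbut-2-enyl)phenyl]-6,8-bis(3-methylbut-2-enyl)chromen-4-one | COc1c(-c2coc3c(CC=C(C)C)c(O)c(CC=C(C)C)c(O)c3c2=O)ccc(OCOC)c1CC=C(C)C | intermediate
21 | 5,7-dihydroxy-3-[4-hydroxy-2-methoxy-3-(3-methylbut-2-enyl)phenyl]-6,8-bis(3-methylbut-2-enyl)chromen-4-one | COc1c(-c2coc3c(CC=C(C)C)c(O)c(CC=C(C)C)c(O)c3c2=O)ccc(O)c1CC=C(C)C | target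

**Step count**

Total: 13 steps. Longest linear sequence: 10 steps (steps 1–6, then 10–13). The three-step branch (steps 7–9) joins at step 10.

**Steps most likely to fail**

Step 10. Deprotonation of the doubly α-substituted chain may stop short of the trianion, so that a partly metalated species closes onto its own ester. The trianion may also take a benzylic proton from the amide instead of adding to it. The fallback avoids the trianion by locking chain C1–C5 in a pyranone ring. It sets out from 14, which is lactonised with DBU in toluene at 80 °C to 4-hydroxy-6-methyl-3,5-bis(3-methylbut-2-enyl)pyran-2-one F1. Two equivalents of LiN(i-Pr)2 in THF at −78 °C convert it into the dianion (hydroxyl and 6-methyl), a known type of pyranone dianion. Acylation at the methyl group with 10 should give 4-hydroxy-6-{3-[2-methoxy-4-(methoxymethoxy)-3-(3-methylbut-2-enyl)phenyl]-2-oxopropyl}-3,5-bis(3-methylbut-2-enyl)pyran-2-one F2. This is the lactone of the triketo ester. Mg(OMe)2 in MeOH opens it, as in step 7, to 16, where the route is rejoined in the flask of step 11.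

Step 11. The two α-substituents may slow attack on the ester so far that cyclisation from the benzylic carbon onto the C3 ketone, or methoxide cleavage of the β-triketone, takes over. The fallback keeps the same ring closure but runs it on the unsubstituted chain, the case with direct precedent, and prenylates afterwards. It sets out from 12, whose trianion (LiN(i-Pr)2, 3 equiv, THF, 0 °C) is acylated with 10 to give methyl 8-[2-methoxy-4-(methoxymethoxy)-3-(3-methylbut-2-enyl)phenyl]-3,5,7-trioxooctanoate F3. Mg(OMe)2 in MeOH should close it to 2-[2-methoxy-4-(methoxymethoxy)-3-(3-methylbut-2-enyl)phenyl]-1-(2,4,6-trihydroxyphenyl)ethanone F4. Twofold C-prenylation of the two free ring positions with 2 in aqueous KOH at 0 °C, a known reaction of acylphloroglucinols, comes back to the route at 18.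

Step 9. The dianion may be alkylated on oxygen or at the terminal methyl if it is not the equilibrated 2,4-species, and proton exchange between product and dianion may lead to over-alkylation. The fallback builds the same compound by acylation instead of a second alkylation of the dioxo ester. It sets out from 2 and commercial methyl acetoacetate. The acetoacetate dianion (NaH, then n-BuLi, THF, 0 °C) is alkylated with 2 at the terminal carbon to give methyl 7-methyl-3-oxooct-6-enoate F5. Alkylation of its monoanion with 2 (K2CO3, acetone) at C2 gives methyl 7-methyl-2-(3-methylbut-2-enyl)-3-oxooct-6-enoate F6. The dianion of F6 (LiN(i-Pr)2, 2.2 equiv, THF, −78 to 0 °C) is acetylated at C4 with N-methoxy-N-methylacetamide, which comes back to the route at 14 and makes steps 7–9 unnecessary.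

**Further compounds**

F1 | step 10 | 4-hydroxy-6-methyl-3,5-bis(3-methylbut-2-enyl)pyran-2-one | Cc1oc(=O)c(CC=C(C)C)c(O)c1CC=C(C)C
F2 | step 10 | 4-hydroxy-6-{3-[2-methoxy-4-(methoxymethoxy)-3-(3-methylbut-2-enyl)phenyl]-2-oxopropyl}-3,5-bis(3-methylbut-2-enyl)pyran-2-one | COc1c(CC(=O)Cc2oc(=O)c(CC=C(C)C)c(O)c2CC=C(C)C)ccc(OCOC)c1CC=C(C)C
F3 | step 11 | methyl 8-[2-methoxy-4-(methoxymethoxy)-3-(3-methylbut-2-enyl)phenyl]-3,5,7-trioxooctanoate | COC(=O)CC(=O)CC(=O)CC(=O)Cc1ccc(OCOC)c(CC=C(C)C)c1OC
F4 | step 11 | 2-[2-methoxy-4-(methoxymethoxy)-3-(3-methylbut-2-enyl)phenyl]-1-(2,4,6-trihydroxyphenyl)ethanone | COc1c(CC(=O)c2c(O)cc(O)cc2O)ccc(OCOC)c1CC=C(C)C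
F5 | step 9 | methyl 7-methyl-3-oxooct-6-enoate | COC(=O)CC(=O)CCC=C(C)C
F6 | step 9 | methyl 7-methyl-2-(3-methylbut-2-enyl)-3-oxooct-6-enoate (racemic) | COC(=O)C(CC=C(C)C)C(=O)CCC=C(C)C
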